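The readings were generated by integration for substances that don't exist, noise included.

We start from the constants that the early readings give, and from them ask how long a flask remembers its past.

| flask | starting material | free catalyst | temperature | remark | time |
|---|---|---|---|---|---|
| beta | 20 mM | 0.67 mM | 65 °C | run made earlier |  |
| delta | 20 mM | 1.5 mM | 80 °C | run made earlier |  |
| eta | 10 mM | 1 mM | 65 °C | run made earlier |  |
| south | 20 mM | 1.0 mM |  | at 70 °C until 2.0 h, from then on at 90 °C | 10 h |
| east | 20 mM | 1.0 mM | 70 °C |  | 10 h |
| south-east | 20 mM | 1.0 mM | 90 °C |  | 10 h |

| run | time / h | target / % | starting material / % |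
|---|---|---|---|
| beta | 1.33 | 4.2 | 89.5 |
| beta | 2.50 | 7.1 | 81.2 |
| beta | 4.00 | 10.8 | 72.1 |
| beta | 5.00 | 13.2 | 67.4 |
| beta | 6.00 | 14.7 | 63.9 |
| delta | 0.833 | 11.5 | 66.1 |
| delta | 1.50 | 15.2 | 51.2 |
| delta | 2.50 | 17.2 | 38.8 |
| delta | 3.00 | 16.5 | 35.3 |
| delta | 4.00 | 16.2 | 31.2 |
| eta | 0.500 | 2.9 | 95.4 |
| eta | 1.50 | 6.7 | 85.7 |
| eta | 3.00 | 13.0 | 74.4 |
| eta | 4.00 | 15.7 | 68.6 |
| eta | 6.00 | 19.5 | 58.6 |

(each reading ± 0.3 percentage points)

* the flask that comes out highest in amount of target, in percent of the starting material charged, or "all alike" when all lie within 1.5 percentage points (south / east / south-east / all alike)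
* target at the end, in percent of the starting material charged, south
* target at the end, in percent of the starting material charged, east
* target at the end, in percent of the starting material charged, south-east



1. Main step alone. Let A be starting material and P target. Replacing A by its mean over the first interval, the eta run gives w, the pseudo-first-order constant of target formation at 1.0 mM free catalyst, as 0.0594 h⁻¹ at 65 °C. The delta run, scaled to that catalyst, gives 0.111 h⁻¹ at 80 °C. A straight line of ln w against temperature gives 0.0731 h⁻¹ at 70 °C and 0.168 h⁻¹ at 90 °C. This step alone puts east at 51.9%.

2. Add a way back. In the delta run, target goes from 17.2% to 16.2% while A keeps falling. We read P/A at the last reading as ρ = 0.519 and use it at every temperature, a rough step. With dP/dt = w(A − P/ρ), target approaches ρA with the relaxation time τ = ρ/[w(ρ + 1)], the time a flask needs to forget its target level. That is 4.68 h at 70 °C and 2.03 h at 90 °C.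

3. Add the other loss. At the end of the delta run, A and target together hold 47.4% of the charge, so A also drains elsewhere: the missing share is 52.6% after 4.00 h in the delta run, more than the 21.9% after 6.00 h in the eta run. Taking eta's value as east's mean A, our reckoning for east is 26.8%.

4. South. After the change the south flask has 8.00 h at 90 °C, so by our reckoning its target level at the change survives by the factor 0.0196, hardly any. On about 14.6% of target at the change, that is 0.29 percentage points, less than the margin. We therefore expect south and south-east to end alike, and below east.

The forecast also names east, with 25% there, a little under our figure, and 3.5% in south and 3.5% in south-east. Its ground: “The south flask spends 8 h at 90 °C and ends similarly low, whatever it built up earlier being lost.”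

The flasks give east as highest: east 22.7%, south 5.79%, south-east 5.63%. The forecast held within its tolerance.

    starting material + free catalyst ⇌ target + free catalyst, rate k1*[starting material]*[free catalyst] forward; the back reaction follows from the equilibrium constant (K = 0.770, k = 76.0 M⁻¹ h⁻¹, Ea = 62.0 kJ mol⁻¹, ΔH = −47.0 kJ mol⁻¹)
    target ⇌ isomer of the product (K = 0.570, k = 0.0170 h⁻¹, Ea = 118 kJ mol⁻¹, ΔH = −58.0 kJ mol⁻¹)
    starting material + free catalyst → spent catalyst (k = 1.10 M⁻¹ h⁻¹, Ea = 77.0 kJ mol⁻¹)
    starting material ⇌ dormant form (K = 1.30, k = 0.100 h⁻¹, Ea = 125 kJ mol⁻¹, ΔH = 60.0 kJ mol⁻¹)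
    (constants at 70 °C)

South and south-east end 0.16 points apart, so the early hours at 70 °C have left little trace, as τ said. What the number doesn't show is how the south-east flask holds its target: striking out the way back from target to starting material raises it from 5.63% to 34.6%, the largest single effect.

For the neighbour of south charged with 2.5 mM free catalyst, τ shrinks to 0.812 h, so catalyst should quicken the approach and leave the end near south's. The flask gives 5.52%, against 5.79%.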